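Remark on the chemistry: the target structure fixes C1 (R) and C3 (S) but leaves the biaryl axis undefined. The route therefore controls only the two carbon stereocentres and carries whatever mixture of axial isomers forms.

## The problem

Target 31 is a 1,2,3-trimethyl-6,8-dimethoxytetrahydroisoquinoline whose C5 is bonded to C1' of a 4,5-dimethoxy-7-methylnaphthalene. The biaryl bond is flanked by the C6 methoxy group and the C4 methylene on one side and by C2'-H and the peri C8'-H on the other, so a cross-coupling would have to join two hindered, electron-rich partners. There are two stereocentres, C3 (S) and C1 (R), cis across nitrogen. C3 has no neighbouring group that could induce it and is best bought as amino acid 16. C1 can then be set last under control of C3, by hydride addition to a C1-methyl iminium ion; the reverse order (methyl nucleophile onto a C1-H iminium ion) would give the trans series. Both arenes (the peri-dimethoxynaphthalene and the resorcinol diether) are easily attacked by oxidants, halogenating agents and free carbocations. A polyketide-type precursor adds a β-amino ketone that can lose nitrogen by retro-Michael reaction and a polycarbonyl chain that can cyclize in more than one way. The enabling feature is the substitution pattern of the isoquinoline benzene ring: oxygen on C6 and C8, carbon on C8a (C1) and C4a (C4), and the naphthyl on C5. The chain C1–C8a–C8–C7–C6–C5–C4a–C4–C3 therefore alternates carbonyl carbons (C1, C8, C6, C4a) with nucleophilic carbons (C8a, C7, C5) and is folded once by a C8a–C4a aldol bond. C5 is the methine between two carbonyls, where the naphthyl can be placed by enolate chemistry before the ring exists.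

## Retrosynthesis

**31 ⇒ 28.** The C1–H bond is cut first (back to iminium chloride 30), then the C1–CH3 bond (back to N-methyl lactam 28). This order is what delivers cis: hydride is the last nucleophile and should enter anti to the C3 methyl group. A cut of C1–C8a (ring closure of a phenethylamine) is the usual neighbour, but it would require the biaryl amine to be made by coupling and gives no reliable cis control. The lactam is one stereocentre and one C–C bond simpler. The forward step must add a methyl carbanion once to a hindered lactam and then reduce the iminium ion face-selectively.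

**28 ⇒ 26 ⇒ 25.** The N2–C1 amide bond is cut to amino ester 27 (freed from carbamate 26), and the two O-methyl bonds are cut to resorcylate 25. The carbamate keeps nitrogen inert during O-methylation, and the ester is exactly what the polyketide fold leaves at C1. The forward lactamization has to take place on a di-ortho-substituted benzoate, which is acceptable because it is intramolecular and six-membered.

**25 ⇒ 21 (key disconnection).** The benzene ring is opened at C8a–C4a (aldol) and the ester C–O bond is traced back to an acylketene masked as a dioxinone. Compared with cutting the biaryl bond (coupling) or two ring bonds at once (cycloaddition), this cut removes the ring and the hindered axis together. In precursor 21 the naphthyl sits on an sp3 methine of an open chain. The forward reaction must select the C8a-to-C4a aldol among the possible closures.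

**21 ⇒ 15 + 18.** The bond between the naphthyl-bearing methine and the carbonyl that becomes C4a is cut. This gives keto-dioxinone 15, which reacts as its dianion 20, and the N-Boc-N-methyl amino acid 18, activated as imidazolide 19. Cutting on the other side of the methine would need the acyl donor of a β-keto acid. The chosen cut divides the molecule into the naphthalene half and the chiral half. It asks for acylation at the benzylic carbon of the dianion and not at the central carbon.

**15 ⇒ 11 + 12.** The bond between the dioxinone methyl carbon and the ketone carbonyl is cut, giving commercial dioxinone 12 (as lithium dienolate 14) and naphthylacetic acid 11 (as chloride 13). This is the standard way to extend dioxinone 12 by one acyl unit.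

**11 ⇒ 10 ⇒ 9.** The aryl–CH2 bond is cut, so that bromide 9 is coupled with a zinc ester enolate to ester 10. This brings in both carbons at once and uses the halogen that the naphthalene synthesis needs anyway.

**9 ⇒ 7 ⇒ 6 ⇒ 5 ⇒ 3 ⇒ 1 + 2.** The oxygenated naphthalene ring is cut at C4'–C4a' (Friedel–Crafts) and at the styrene double bond (Stobbe condensation of aldehyde 1 with succinate 2). The bromine of 1 blocks one ortho position, so ring closure must occur next to the methoxy group and gives the peri-dioxygenated pattern of 5. The same bromine later becomes the coupling handle at C1'. The ester of 5 is taken down to the C7' methyl group through alcohols 6 and 7.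

**18 ⇒ 17 ⇒ 16.** Both N–C bonds to the carbamate and to methyl are cut back to (S)-3-aminobutanoic acid 16, whose stereocentre is never adjacent to an acidic position in the route.

## Roads not taken

**Alternative 1:** Here the naphthalene would be built last. Naphthol ester A1 is cut at C7'–C8' and C5'–C6' back to 3-arylphthalide A2 and tert-butyl acrylate A3. In the forward sense the anion of A2, formed with a lithium amide base, adds to A3, closes by Dieckmann reaction on the lactone and is dehydrated by acid. Its merits are that the heterocycle with both stereocentres is finished before the key step, that it never meets polycarbonyl enolate chemistry, and that the axis arises without a cross-coupling. In that respect it is safer than the chosen plan, which carries a β-amino ketone through a basic step. Its weak points are these: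
- The anion of A2 is tertiary, doubly benzylic and flanked by the C6 methoxy group and C4, and the Michael step must create a quaternary carbon next to the future axis in an intermolecular reaction.
- A2 presupposes a complete cis heterocycle metalated at C5.
- A1 still carries a surplus ester that has to be cleaved and decarboxylated, a naphthol to methylate and a carbamate to reduce.

The chosen plan sets against this an intramolecular ring closure remote from the aryl-bearing carbon and a carboxyl carbon that is used as C1 instead of being discarded.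

**Alternative 2:** The benzene ring of aryl ketone A4 is cut at C5–C4a and C8–C8a into silyloxydiene A5 and amino alkynone A6. A thermal [4+2] cycloaddition, followed by elimination of the acetal methoxy group and desilylation, would aromatize the ring and create the axis. This road is better in two respects: A4 already has the acetyl group at the C1 oxidation level, so no organometallic addition to a lactam is needed, and it differentiates O6 from O8. Its weak points are these:
- The bond C5–C4a must form intermolecularly between a diene terminus that carries the naphthyl group and an alkyne carbon that carries the aminopropyl chain.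
- A terminal aryl group on a 1,1-dioxygenated diene lowers its reactivity and makes the geometry of A5 critical.
- A5 is a hydrolytically labile ketene acetal that would itself have to be made from acid 11.
- A6 has propargylic hydrogens next to a ynone and can isomerize to an allene.

The chosen plan cannot match the short end game of this road. It sets against it a ring closure that is intramolecular, runs under carbonate at room temperature from a stable precursor, and forms no bond at the naphthyl-bearing carbon.

**Alternative 3:** Phenol A7 is cut back to diazo ketone A8 and methoxyacetylene A9, with A8 derived from the meso piperidinone A10. Irradiation would trigger Wolff rearrangement, [2+2] capture of A9, four-electron ring opening and six-electron ring closure to build the benzene ring on the finished heterocycle. Its merit is that the cis relation of C1 and C3 is guaranteed by A10 and does not depend on an iminium reduction. In that respect it is more secure than the chosen plan, and it also differentiates O6 from O8. Its weak points are these: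
- A10 is meso, so the absolute configuration must come from an enantiotopic-group-selective enolization or a resolution.
- A8 needs several steps (enol derivative, acylation with the naphthylacetyl unit, diazo transfer).
- A9 is volatile and unstable.
- The [2+2] step must occur at a ketene carbon that bears the naphthyl group.

The chosen plan sets against this absolute configuration from the chiral pool, a thermal key step and a shorter sequence.

Key step: step 12

## Route

**Step 1**
Reactants: 1 2-bromo-5-methoxybenzaldehyde; 2 diethyl succinate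
Product: 3 (E)-4-(2-bromo-5-methoxyphenyl)-3-(ethoxycarbonyl)but-3-enoic acid
Conditions: NaOEt, EtOH, reflux; aq. HCl
Reagents that add atoms: none
Why: Stobbe condensation: the succinate enolate adds to the aldehyde, the alkoxide lactonizes onto the distal ester and base-induced opening should give the (E)-half-ester, with the aryl group cis to the CH2CO2H arm as needed for ring closure.

**Step 2**
Reactants: 3 (E)-4-(2-bromo-5-methoxyphenyl)-3-(ethoxycarbonyl)but-3-enoic acid
Product: 5 ethyl 4-acetoxy-8-bromo-5-methoxy-2-naphthoate, via naphthol ester 4 (not isolated)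
Conditions: Ac2O, NaOAc, 140 °C
Reagents that add atoms: acetic anhydride, CC(=O)OC(C)=O
Why: Intramolecular Friedel–Crafts acylation by the acid activated with Ac2O can only occur at the free position ortho to the side chain (the other is blocked by bromine); enolization gives naphthol 4, which is O-acetylated in the same pot.

**Step 3**
Reactants: 5 ethyl 4-acetoxy-8-bromo-5-methoxy-2-naphthoate
Product: 6 5-bromo-3-(hydroxymethyl)-8-methoxynaphthalen-1-ol
Conditions: i-Bu2AlH (6 equiv), CH2Cl2, −78 → 0 °C; aq. HCl
Reagents that add atoms: none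
Why: Ester reduction with i-Bu2AlH takes the ethyl ester to the primary alcohol and cleaves the aryl acetate reductively, while the aryl bromide is inert to this hydride.

**Step 4**
Reactants: 6 5-bromo-3-(hydroxymethyl)-8-methoxynaphthalen-1-ol
Product: 7 (8-bromo-4,5-dimethoxynaphthalen-2-yl)methanol
Conditions: MeI, K2CO3, acetone, reflux
Reagents that add atoms: iodomethane, CI
Why: Williamson ether synthesis; carbonate deprotonates only the naphthol, so the benzylic alcohol is left free.

**Step 5**
Reactants: 7 (8-bromo-4,5-dimethoxynaphthalen-2-yl)methanol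
Product: 9 1-bromo-4,5-dimethoxy-7-methylnaphthalene, via mesylate 8 (not isolated)
Conditions: MsCl, Et3N, THF, 0 °C; then LiBHEt3, 0 °C → rt
Reagents that add atoms: none
Why: Sulfonate formation followed by SN2 hydride displacement; LiBHEt3 reduces primary benzylic sulfonates (or the chloride that may form from them) quickly and does not touch aryl bromides.

**Step 6**
Reactants: 9 1-bromo-4,5-dimethoxy-7-methylnaphthalene
Product: 10 ethyl 2-(4,5-dimethoxy-7-methylnaphthalen-1-yl)acetate
Conditions: BrZnCH2CO2Et (from ethyl bromoacetate, Zn, THF), Pd2(dba)3 (cat.), XPhos (cat.), THF, 65 °C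
Reagents that add atoms: ethyl bromoacetate (as its zinc reagent), CCOC(=O)CBr
Why: Negishi-type coupling of a Reformatsky zinc enolate (palladium-catalysed ester α-arylation): zerovalent palladium inserts into the C–Br bond, the zinc enolate transmetalates and reductive elimination forms the aryl–CH2 bond; the bulky biaryl phosphine handles the electron-rich 1-naphthyl bromide.

**Step 7**
Reactants: 10 ethyl 2-(4,5-dimethoxy-7-methylnaphthalen-1-yl)acetate
Product: 11 2-(4,5-dimethoxy-7-methylnaphthalen-1-yl)acetic acid
Conditions: LiOH, THF/MeOH/H2O, rt; aq. HCl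
Reagents that add atoms: lithium hydroxide, [Li+].[OH-]
Why: Ester saponification of an unhindered arylacetate.

**Step 8**
Reactants: 11 2-(4,5-dimethoxy-7-methylnaphthalen-1-yl)acetic acid; 12 2,2,6-trimethyl-4H-1,3-dioxin-4-one
Product: 15 6-[3-(4,5-dimethoxy-7-methylnaphthalen-1-yl)-2-oxopropyl]-2,2-dimethyl-4H-1,3-dioxin-4-one, via acid chloride 13 (not isolated), via lithium dienolate 14 (not isolated)
Conditions: 11, (COCl)2, DMF (cat.), CH2Cl2, 0 °C → rt, evaporate; 12 (2.2 equiv), LiN(SiMe3)2 (2.2 equiv), THF, −78 °C; add 13, −78 °C; aq. NH4Cl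
Reagents that add atoms: none
Why: Acid chloride formation, then C-acylation at the γ-carbon of the dioxinone lithium dienolate (vinylogous Claisen condensation); two equivalents of dienolate are used because product 15 is more acidic than 12.

**Step 9**
Reactants: 16 (S)-3-aminobutanoic acid
Product: 17 (S)-3-[(tert-butoxycarbonyl)amino]butanoic acid
Conditions: Boc2O, NaOH, dioxane/H2O, 0 °C → rt; aq. HCl to pH 3
Reagents that add atoms: di-tert-butyl dicarbonate, CC(C)(C)OC(=O)OC(=O)OC(C)(C)C
Why: Carbamate formation under Schotten–Baumann conditions; the stereocentre is not involved.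

**Step 10**
Reactants: 17 (S)-3-[(tert-butoxycarbonyl)amino]butanoic acid
Product: 18 (S)-3-[(tert-butoxycarbonyl)(methyl)amino]butanoic acid
Conditions: NaH (3 equiv), MeI (excess), THF, 0 °C → rt; aq. HCl to pH 3
Reagents that add atoms: iodomethane, CI
Why: N-Methylation of the sodium salt of a Boc amino acid; the sodium carboxylate is not alkylated in THF and the β-stereocentre bears no acidic hydrogen.

**Step 11**
Reactants: 15 6-[3-(4,5-dimethoxy-7-methylnaphthalen-1-yl)-2-oxopropyl]-2,2-dimethyl-4H-1,3-dioxin-4-one; 18 (S)-3-[(tert-butoxycarbonyl)(methyl)amino]butanoic acid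
Product: 21 tert-butyl [(2S)-5-(4,5-dimethoxy-7-methylnaphthalen-1-yl)-7-(2,2-dimethyl-4-oxo-4H-1,3-dioxin-6-yl)-4,6-dioxoheptan-2-yl](methyl)carbamate, via acyl imidazole 19 (not isolated), via dilithio dianion 20 (not isolated)
Conditions: 18, carbonyldiimidazole, THF, rt; 15, LiN(i-Pr)2 (3.1 equiv), THF, −78 °C; add 19 (1.5 equiv), −78 → −30 °C; AcOH
Reagents that add atoms: none
Why: γ-Acylation of a 1,3-dicarbonyl dianion (Hauser-type), as known for keto-dioxinones: the second deprotonation takes the benzylic CH2, this more basic carbanion attacks the imidazolide, and the third equivalent of base absorbs the acidic methine proton of 21. Compound 21 is expected as epimers and enol forms at that carbon, which is of no consequence because it becomes aromatic.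

**Step 12**
Reactants: 21 tert-butyl [(2S)-5-(4,5-dimethoxy-7-methylnaphthalen-1-yl)-7-(2,2-dimethyl-4-oxo-4H-1,3-dioxin-6-yl)-4,6-dioxoheptan-2-yl](methyl)carbamate
Product: 25 methyl (S)-2-{2-[(tert-butoxycarbonyl)(methyl)amino]propyl}-3-(4,5-dimethoxy-7-methylnaphthalen-1-yl)-4,6-dihydroxybenzoate, via acylketene 22 (not isolated), via trioxo ester 23 (not isolated), via cyclic aldol 24 (not isolated)
Conditions: MeOH (10 equiv), toluene, 110 °C (sealed); cool; Cs2CO3 (2 equiv), MeOH, rt; then AcOH
Reagents that add atoms: methanol, CO
Why: On heating, 21 loses acetone by retro-[4+2] to acylketene 22, which excess methanol captures as trioxo ester 23 (chain numbered from the ester carbon). Cs2CO3 then forms the enolate at the C2 methylene between ester and ketone, which adds to the C7 ketone in a 6-(enolexo)-exo-trig aldol reaction (isoquinoline bond C8a–C4a) to give 24; E1cB loss of water and enolization, completed on acidification, should give the benzene ring of 25. The closest known reaction type is the thermolysis, alcohol capture and carbonate-mediated aromatization of diketo-dioxinones to resorcylates, which also tolerates a carbon substituent on the central chain carbon. No lasting stereocentre is created: the carbinol and methine centres of 24 vanish on aromatization, the amine-bearing carbon is β to the ketone and cannot epimerize, and the biaryl axis forms without control. The step needs the C2 enolate to close in preference to the C8 enolate (the other fold), to Claisen closure from C6 and to lactonization to a pyrone. C2 is the only doubly activated methylene that reaches a ketone through a six-membered transition state, the naphthyl-bearing C6 enolate has no closure that ends in an aromatic ring, and excess methanol keeps the ketene from internal capture. Carbonate at room temperature is mild enough that the N-methyl carbamate should not be expelled from the β-amino ketone, and aromatization removes that ketone irreversibly.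

**Step 13**
Reactants: 25 methyl (S)-2-{2-[(tert-butoxycarbonyl)(methyl)amino]propyl}-3-(4,5-dimethoxy-7-methylnaphthalen-1-yl)-4,6-dihydroxybenzoate
Product: 26 methyl (S)-2-{2-[(tert-butoxycarbonyl)(methyl)amino]propyl}-3-(4,5-dimethoxy-7-methylnaphthalen-1-yl)-4,6-dimethoxybenzoate
Conditions: MeI (excess), K2CO3, DMF, 40 °C
Reagents that add atoms: iodomethane, CI
Why: Williamson methylation of both phenols; the chelated hydroxyl ortho to the ester and the hindered one next to the naphthyl need a polar solvent and gentle heating, and the fully substituted carbamate nitrogen cannot be alkylated.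

**Step 14**
Reactants: 26 methyl (S)-2-{2-[(tert-butoxycarbonyl)(methyl)amino]propyl}-3-(4,5-dimethoxy-7-methylnaphthalen-1-yl)-4,6-dimethoxybenzoate
Product: 28 (S)-5-(4,5-dimethoxy-7-methylnaphthalen-1-yl)-6,8-dimethoxy-2,3-dimethyl-3,4-dihydroisoquinolin-1(2H)-one, via amine hydrochloride 27 (not isolated)
Conditions: 4 M HCl in dioxane, rt; evaporate; AlMe3 (3 equiv), toluene, 0 → 90 °C; aq. HCl
Reagents that add atoms: none
Why: Acidolysis of the Boc group (chloride captures the tert-butyl cation), then Weinreb-type aminolysis of the ester by the aluminium amide formed from the amine hydrochloride and AlMe3, a 6-exo-trig lactamization that overcomes the di-ortho-substituted benzoate; C3 is not epimerizable.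

**Step 15**
Reactants: 28 (S)-5-(4,5-dimethoxy-7-methylnaphthalen-1-yl)-6,8-dimethoxy-2,3-dimethyl-3,4-dihydroisoquinolin-1(2H)-one
Product: 31 (1R,3S)-5-(4,5-dimethoxy-7-methylnaphthalen-1-yl)-6,8-dimethoxy-1,2,3-trimethyl-1,2,3,4-tetrahydroisoquinoline, via lithium carbinolamine 29 (not isolated), via iminium chloride 30 (not isolated)
Conditions: MeLi (3 equiv), THF, −78 → 0 °C; HCl in MeOH, 0 °C; NaBH4 (excess), MeOH, −78 → 0 °C
Reagents that add atoms: methyllithium, [Li]C
Why: Organolithium addition to a tertiary lactam stops at the tetrahedral lithium carbinolamine 29, and acid ionizes it to the 3,4-dihydroisoquinolinium ion 30. The C3 methyl group of 30 sits pseudoaxial to avoid allylic strain with N-methyl, so borohydride should attack C1 anti to it; the new C1–H is then trans to the C3 methyl and the two methyl groups are cis, that is (1R,3S).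

## Compound list

1 | 2-bromo-5-methoxybenzaldehyde | COc1ccc(Br)c(C=O)c1 | starting material
2 | diethyl succinate | CCOC(=O)CCC(=O)OCC | starting material
3 | (E)-4-(2-bromo-5-methoxyphenyl)-3-(ethoxycarbonyl)but-3-enoic acid | CCOC(=O)/C(=C/c1cc(OC)ccc1Br)CC(=O)O | intermediate
4 | ethyl 8-bromo-4-hydroxy-5-methoxy-2-naphthoate | CCOC(=O)c1cc(O)c2c(OC)ccc(Br)c2c1 | intermediate (not isolated)
5 | ethyl 4-acetoxy-8-bromo-5-methoxy-2-naphthoate | CCOC(=O)c1cc(OC(C)=O)c2c(OC)ccc(Br)c2c1 | intermediate
6 | 5-bromo-3-(hydroxymethyl)-8-methoxynaphthalen-1-ol | OCc1cc(O)c2c(OC)ccc(Br)c2c1 | intermediate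
7 | (8-bromo-4,5-dimethoxynaphthalen-2-yl)methanol | OCc1cc(OC)c2c(OC)ccc(Br)c2c1 | intermediate
8 | (8-bromo-4,5-dimethoxynaphthalen-2-yl)methyl methanesulfonate | CS(=O)(=O)OCc1cc(OC)c2c(OC)ccc(Br)c2c1 | intermediate (not isolated)
9 | 1-bromo-4,5-dimethoxy-7-methylnaphthalene | Cc1cc(OC)c2c(OC)ccc(Br)c2c1 | intermediate
10 | ethyl 2-(4,5-dimethoxy-7-methylnaphthalen-1-yl)acetate | CCOC(=O)Cc1ccc(OC)c2c(OC)cc(C)cc12 | intermediate
11 | 2-(4,5-dimethoxy-7-methylnaphthalen-1-yl)acetic acid | OC(=O)Cc1ccc(OC)c2c(OC)cc(C)cc12 | intermediate
12 | 2,2,6-trimethyl-4H-1,3-dioxin-4-one | CC1=CC(=O)OC(C)(C)O1 | starting material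
13 | 2-(4,5-dimethoxy-7-methylnaphthalen-1-yl)acetyl chloride | ClC(=O)Cc1ccc(OC)c2c(OC)cc(C)cc12 | intermediate (not isolated)
14 | lithium 2,2-dimethyl-6-methylene-6H-1,3-dioxin-4-olate (dienolate of 12) | [Li+].C=C1C=C([O-])OC(C)(C)O1 | intermediate (not isolated)
15 | 6-[3-(4,5-dimethoxy-7-methylnaphthalen-1-yl)-2-oxopropyl]-2,2-dimethyl-4H-1,3-dioxin-4-one | CC1(C)OC(=O)C=C(CC(=O)Cc2ccc(OC)c3c(OC)cc(C)cc23)O1 | intermediate
16 | (S)-3-aminobutanoic acid | C[C@H](N)CC(=O)O | starting material
17 | (S)-3-[(tert-butoxycarbonyl)amino]butanoic acid | C[C@H](NC(=O)OC(C)(C)C)CC(=O)O | intermediate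
18 | (S)-3-[(tert-butoxycarbonyl)(methyl)amino]butanoic acid | C[C@H](N(C)C(=O)OC(C)(C)C)CC(=O)O | intermediate
19 | tert-butyl (S)-[4-(1H-imidazol-1-yl)-4-oxobutan-2-yl](methyl)carbamate | C[C@H](N(C)C(=O)OC(C)(C)C)CC(=O)n1ccnc1 | intermediate (not isolated)
20 | dilithium dianion of 15 (enolate oxygen and benzylic carbon) | [Li+].[Li+].CC1(C)OC(=O)C=C(C=C([O-])[CH-]c2ccc(OC)c3c(OC)cc(C)cc23)O1 | intermediate (not isolated)
21 | tert-butyl [(2S)-5-(4,5-dimethoxy-7-methylnaphthalen-1-yl)-7-(2,2-dimethyl-4-oxo-4H-1,3-dioxin-6-yl)-4,6-dioxoheptan-2-yl](methyl)carbamate | CC1(C)OC(=O)C=C(CC(=O)C(C(=O)C[C@H](C)N(C)C(=O)OC(C)(C)C)c2ccc(OC)c3c(OC)cc(C)cc23)O1 | intermediate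
22 | acylketene from 21: tert-butyl [(2S)-5-(4,5-dimethoxy-7-methylnaphthalen-1-yl)-4,6,8,10-tetraoxodec-9-en-2-yl](methyl)carbamate | O=C=CC(=O)CC(=O)C(C(=O)C[C@H](C)N(C)C(=O)OC(C)(C)C)c1ccc(OC)c2c(OC)cc(C)cc12 | intermediate (not isolated)
23 | methyl (9S)-9-[(tert-butoxycarbonyl)(methyl)amino]-6-(4,5-dimethoxy-7-methylnaphthalen-1-yl)-3,5,7-trioxodecanoate | COC(=O)CC(=O)CC(=O)C(C(=O)C[C@H](C)N(C)C(=O)OC(C)(C)C)c1ccc(OC)c2c(OC)cc(C)cc12 | intermediate (not isolated)
24 | methyl 2-{(2S)-2-[(tert-butoxycarbonyl)(methyl)amino]propyl}-2-hydroxy-3-(4,5-dimethoxy-7-methylnaphthalen-1-yl)-4,6-dioxocyclohexane-1-carboxylate | COC(=O)C1C(=O)CC(=O)C(c2ccc(OC)c3c(OC)cc(C)cc23)C1(O)C[C@H](C)N(C)C(=O)OC(C)(C)C | intermediate (not isolated)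
25 | methyl (S)-2-{2-[(tert-butoxycarbonyl)(methyl)amino]propyl}-3-(4,5-dimethoxy-7-methylnaphthalen-1-yl)-4,6-dihydroxybenzoate | COC(=O)c1c(O)cc(O)c(-c2ccc(OC)c3c(OC)cc(C)cc23)c1C[C@H](C)N(C)C(=O)OC(C)(C)C | intermediate
26 | methyl (S)-2-{2-[(tert-butoxycarbonyl)(methyl)amino]propyl}-3-(4,5-dimethoxy-7-methylnaphthalen-1-yl)-4,6-dimethoxybenzoate | COC(=O)c1c(OC)cc(OC)c(-c2ccc(OC)c3c(OC)cc(C)cc23)c1C[C@H](C)N(C)C(=O)OC(C)(C)C | intermediate
27 | methyl (S)-3-(4,5-dimethoxy-7-methylnaphthalen-1-yl)-4,6-dimethoxy-2-[2-(methylamino)propyl]benzoate hydrochloride | COC(=O)c1c(OC)cc(OC)c(-c2ccc(OC)c3c(OC)cc(C)cc23)c1C[C@H](C)NC.Cl | intermediate (not isolated)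
28 | (S)-5-(4,5-dimethoxy-7-methylnaphthalen-1-yl)-6,8-dimethoxy-2,3-dimethyl-3,4-dihydroisoquinolin-1(2H)-one | COc1cc(OC)c2c(c1-c1ccc(OC)c3c(OC)cc(C)cc13)C[C@H](C)N(C)C2=O | intermediate
29 | lithium (3S)-5-(4,5-dimethoxy-7-methylnaphthalen-1-yl)-6,8-dimethoxy-1,2,3-trimethyl-1,2,3,4-tetrahydroisoquinolin-1-olate | COc1cc(OC)c2c(c1-c1ccc(OC)c3c(OC)cc(C)cc13)C[C@H](C)N(C)C2(C)[O-].[Li+] | intermediate (not isolated)
30 | (S)-5-(4,5-dimethoxy-7-methylnaphthalen-1-yl)-6,8-dimethoxy-1,2,3-trimethyl-3,4-dihydroisoquinolin-2-ium chloride | COc1cc(OC)c2c(c1-c1ccc(OC)c3c(OC)cc(C)cc13)C[C@H](C)[N+](C)=C2C.[Cl-] | intermediate (not isolated)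
31 | (1R,3S)-5-(4,5-dimethoxy-7-methylnaphthalen-1-yl)-6,8-dimethoxy-1,2,3-trimethyl-1,2,3,4-tetrahydroisoquinoline | COc1cc(OC)c2c(c1-c1ccc(OC)c3c(OC)cc(C)cc13)C[C@H](C)N(C)[C@@H]2C | target

## Step count and least certain steps

Total: 15 steps. Longest linear sequence: 13 steps (from 1 through steps 1–8 and 11–15). The amino acid branch (steps 9 and 10) joins at step 11.

**Step 12 (key step).** The process most likely to fail is the aldol closure itself. The ketone that must be attacked lies next to the naphthyl-bearing methine, and under carbonate this diketone exists largely as an aryl-stabilized enolate, so closure may be slow. Lactonization of the enolized chain onto the ester (pyrone formation), retro-Claisen cleavage by methoxide or β-elimination of the carbamate could then take over. The fallback removes the aryl group from the chain and makes the axis by cross-coupling. It sets out from 12, from 18 (as 19) and from 9, and comes back at 26.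
- Dioxinone 12 would be acylated through its dienolate with acetyl chloride to 2,2-dimethyl-6-(2-oxopropyl)-4H-1,3-dioxin-4-one F1.
- Its dianion would be acylated with imidazolide 19 to the unsubstituted diketo-dioxinone, tert-butyl [(2S)-7-(2,2-dimethyl-4-oxo-4H-1,3-dioxin-6-yl)-4,6-dioxoheptan-2-yl](methyl)carbamate F2.
- The same thermolysis, methanol capture and carbonate aromatization would give methyl (S)-2-{2-[(tert-butoxycarbonyl)(methyl)amino]propyl}-4,6-dihydroxybenzoate F3.
- MeI and K2CO3 would give the dimethyl ether, methyl (S)-2-{2-[(tert-butoxycarbonyl)(methyl)amino]propyl}-4,6-dimethoxybenzoate F4.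
- N-Bromosuccinimide in MeCN should brominate para to the C6 methoxy group, between the side chain and the C4 methoxy group, to give methyl (S)-3-bromo-2-{2-[(tert-butoxycarbonyl)(methyl)amino]propyl}-4,6-dimethoxybenzoate F5.
- Suzuki–Miyaura coupling of F5 with (4,5-dimethoxy-7-methylnaphthalen-1-yl)boronic acid F6 (from 9 by n-BuLi and B(Oi-Pr)3) under Pd(OAc)2, SPhos and K3PO4 would return to 26.

**Step 11.** The likely failure is proton transfer instead of C-acylation. The imidazolide has acidic hydrogens α to its carbonyl and may be deprotonated by the dianion or by excess amide base, with ketene formation or loss of the carbamate by β-elimination. The acidic product can also quench unreacted dianion. The fallback replaces the acylation by an aldol addition and an oxidation. It sets out from 18 and from 15 (as dianion 20) and comes back at 21.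
- Acid 18 would be converted with N,O-dimethylhydroxylamine hydrochloride and a carbodiimide into the Weinreb amide, tert-butyl (S)-{4-[methoxy(methyl)amino]-4-oxobutan-2-yl}(methyl)carbamate F7.
- LiAlH4 at low temperature would reduce it to tert-butyl (S)-methyl(4-oxobutan-2-yl)carbamate F8.
- Dianion 20 would add to F8 at −78 °C at its benzylic carbon to give the β-hydroxy ketone, tert-butyl [(2S)-5-(4,5-dimethoxy-7-methylnaphthalen-1-yl)-7-(2,2-dimethyl-4-oxo-4H-1,3-dioxin-6-yl)-4-hydroxy-6-oxoheptan-2-yl](methyl)carbamate F9.
- Dess–Martin periodinane would oxidize F9 to 21.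

**Step 15.** The likely failure is incomplete addition of MeLi to the electron-rich lactam carbonyl, which is flanked by the C8 methoxy group, or reversion of the adduct on quenching. A second risk is loss of facial selectivity in the hydride delivery if the C3 methyl group does not hold the pseudoaxial position. The fallback replaces carbonyl addition by carbonyl methylenation. It sets out from 28 and comes back at 30. Petasis methylenation with Cp2TiMe2 in toluene at 75 °C would give the enamine, (S)-5-(4,5-dimethoxy-7-methylnaphthalen-1-yl)-6,8-dimethoxy-2,3-dimethyl-1-methylene-1,2,3,4-tetrahydroisoquinoline F10. Protonation of F10 with HCl in MeOH gives 30, which is reduced with NaBH4 as in step 15.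

**Step 8.** The likely failure is deprotonation of the arylacetyl chloride by the dienolate to an aryl ketene, which then dimerizes or is O-acylated, together with consumption of dienolate by the more acidic product. The fallback replaces the acylation by a vinylogous Mukaiyama aldol reaction and an oxidation. It sets out from 10 and 12 and comes back at 15.
- Ester 10 would be reduced with i-Bu2AlH at −78 °C to 2-(4,5-dimethoxy-7-methylnaphthalen-1-yl)acetaldehyde F11.
- Dioxinone 12 would be silylated (LiN(i-Pr)2, Me3SiCl) to [(2,2-dimethyl-6-methylene-6H-1,3-dioxin-4-yl)oxy]trimethylsilane F12.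
- BF3·OEt2 at −78 °C would join them to 6-[3-(4,5-dimethoxy-7-methylnaphthalen-1-yl)-2-hydroxypropyl]-2,2-dimethyl-4H-1,3-dioxin-4-one F13.
- Dess–Martin periodinane would oxidize F13 to 15.

## Further compounds

F1 | step 12 | 2,2-dimethyl-6-(2-oxopropyl)-4H-1,3-dioxin-4-one | CC(=O)CC1=CC(=O)OC(C)(C)O1
F2 | step 12 | tert-butyl [(2S)-7-(2,2-dimethyl-4-oxo-4H-1,3-dioxin-6-yl)-4,6-dioxoheptan-2-yl](methyl)carbamate | CC1(C)OC(=O)C=C(CC(=O)CC(=O)C[C@H](C)N(C)C(=O)OC(C)(C)C)O1
F3 | step 12 | methyl (S)-2-{2-[(tert-butoxycarbonyl)(methyl)amino]propyl}-4,6-dihydroxybenzoate | COC(=O)c1c(O)cc(O)cc1C[C@H](C)N(C)C(=O)OC(C)(C)C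
F4 | step 12 | methyl (S)-2-{2-[(tert-butoxycarbonyl)(methyl)amino]propyl}-4,6-dimethoxybenzoate | COC(=O)c1c(OC)cc(OC)cc1C[C@H](C)N(C)C(=O)OC(C)(C)C
F5 | step 12 | methyl (S)-3-bromo-2-{2-[(tert-butoxycarbonyl)(methyl)amino]propyl}-4,6-dimethoxybenzoate | COC(=O)c1c(OC)cc(OC)c(Br)c1C[C@H](C)N(C)C(=O)OC(C)(C)C
F6 | step 12 | (4,5-dimethoxy-7-methylnaphthalen-1-yl)boronic acid | OB(O)c1ccc(OC)c2c(OC)cc(C)cc12
F7 | step 11 | tert-butyl (S)-{4-[methoxy(methyl)amino]-4-oxobutan-2-yl}(methyl)carbamate | C[C@H](N(C)C(=O)OC(C)(C)C)CC(=O)N(C)OC
F8 | step 11 | tert-butyl (S)-methyl(4-oxobutan-2-yl)carbamate | C[C@H](N(C)C(=O)OC(C)(C)C)CC=O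
F9 | step 11 | tert-butyl [(2S)-5-(4,5-dimethoxy-7-methylnaphthalen-1-yl)-7-(2,2-dimethyl-4-oxo-4H-1,3-dioxin-6-yl)-4-hydroxy-6-oxoheptan-2-yl](methyl)carbamate | CC1(C)OC(=O)C=C(CC(=O)C(C(O)C[C@H](C)N(C)C(=O)OC(C)(C)C)c2ccc(OC)c3c(OC)cc(C)cc23)O1
F10 | step 15 | (S)-5-(4,5-dimethoxy-7-methylnaphthalen-1-yl)-6,8-dimethoxy-2,3-dimethyl-1-methylene-1,2,3,4-tetrahydroisoquinoline | COc1cc(OC)c2c(c1-c1ccc(OC)c3c(OC)cc(C)cc13)C[C@H](C)N(C)C2=C
F11 | step 8 | 2-(4,5-dimethoxy-7-methylnaphthalen-1-yl)acetaldehyde | O=CCc1ccc(OC)c2c(OC)cc(C)cc12
F12 | step 8 | [(2,2-dimethyl-6-methylene-6H-1,3-dioxin-4-yl)oxy]trimethylsilane | C=C1C=C(O[Si](C)(C)C)OC(C)(C)O1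
F13 | step 8 | 6-[3-(4,5-dimethoxy-7-methylnaphthalen-1-yl)-2-hydroxypropyl]-2,2-dimethyl-4H-1,3-dioxin-4-one | CC1(C)OC(=O)C=C(CC(O)Cc2ccc(OC)c3c(OC)cc(C)cc23)O1
A1 | alternative 1 | tert-butyl 1-hydroxy-8-methoxy-6-methyl-4-[(1R,3S)-6,8-dimethoxy-2-(methoxycarbonyl)-1,3-dimethyl-1,2,3,4-tetrahydroisoquinolin-5-yl]-2-naphthoate | COc1cc(OC)c2c(c1-c1cc(C(=O)OC(C)(C)C)c(O)c3c(OC)cc(C)cc13)C[C@H](C)N(C(=O)OC)[C@@H]2C
A2 | alternative 1 | methyl (1R,3S)-6,8-dimethoxy-5-(4-methoxy-6-methyl-3-oxo-1,3-dihydroisobenzofuran-1-yl)-1,3-dimethyl-3,4-dihydroisoquinoline-2(1H)-carboxylate | COc1cc(C)cc2c1C(=O)OC2c1c(OC)cc(OC)c2c1C[C@H](C)N(C(=O)OC)[C@@H]2C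
A3 | alternative 1 | tert-butyl acrylate | C=CC(=O)OC(C)(C)C
A4 | alternative 2 | tert-butyl (S)-{1-[2-acetyl-3-hydroxy-5-methoxy-6-(4,5-dimethoxy-7-methylnaphthalen-1-yl)phenyl]propan-2-yl}(methyl)carbamate | COc1cc(O)c(C(C)=O)c(C[C@H](C)N(C)C(=O)OC(C)(C)C)c1-c1ccc(OC)c2c(OC)cc(C)cc12
A5 | alternative 2 | {[4-(4,5-dimethoxy-7-methylnaphthalen-1-yl)-1,3-dimethoxybuta-1,3-dien-1-yl]oxy}trimethylsilane | COC(=Cc1ccc(OC)c2c(OC)cc(C)cc12)C=C(OC)O[Si](C)(C)C
A6 | alternative 2 | tert-butyl (S)-methyl(6-oxohept-4-yn-2-yl)carbamate | CC(=O)C#CC[C@H](C)N(C)C(=O)OC(C)(C)C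
A7 | alternative 3 | methyl (1R,3S)-8-hydroxy-6-methoxy-5-(4,5-dimethoxy-7-methylnaphthalen-1-yl)-1,3-dimethyl-3,4-dihydroisoquinoline-2(1H)-carboxylate | COc1cc(O)c2c(c1-c1ccc(OC)c3c(OC)cc(C)cc13)C[C@H](C)N(C(=O)OC)[C@@H]2C
A8 | alternative 3 | methyl (2S,6R)-4-[2-diazo-2-(4,5-dimethoxy-7-methylnaphthalen-1-yl)acetyl]-2,6-dimethyl-3,6-dihydropyridine-1(2H)-carboxylate | [N-]=[N+]=C(c1ccc(OC)c2c(OC)cc(C)cc12)C(=O)C1=C[C@@H](C)N(C(=O)OC)[C@@H](C)C1
A9 | alternative 3 | methoxyacetylene | COC#C
A10 | alternative 3 | methyl (2R,6S)-2,6-dimethyl-4-oxopiperidine-1-carboxylate (meso, cis) | COC(=O)N1[C@@H](C)CC(=O)C[C@H]1C
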